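The benzoate ring carries oxygen on C2 and C4 and carbon on C1 and C6, the pattern of a folded 3,5,7-triketo ester. Its C1 carboxyl, crowded by the C2 hydroxyl and the C6 chain, is bound to a secondary carbinol oxygen, so one acylketene can supply both the ester C(=O)-O bond and the six ring carbons.
Cuts: after removal of the two O-benzyl groups and the 4-O-methyl group, the ester C(=O)-O bond and the C1-C6 ring bond are cut together. This gives a diketo-dioxinone (acetoxy half) and an 11-arylundecan-4-ol (resorcinol half).
The diketo-dioxinone is cut between the chain ketone and its alpha carbon (acid chloride plus allyl keto-ester dioxinone), and the alcohol is cut at the aryl-CH2 bond (B-alkyl Suzuki coupling). Each carbinol chain is cut at the CH2-CH2 bond beta to oxygen (epoxide plus alkenyl Grignard reagent).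
Forward order: the resorcinol and dioxinone rings are bought and both chains are grown from the epoxide. One chain is attached to the dioxinone by C-acylation and the other to the resorcinol ring, and the benzoate ring arises last, from the dioxinone, as the halves unite; methylation and hydrogenolysis finish the route.
Stereochemistry: both (R) centres come from (R)-2-propyloxirane, opened twice at its CH2 group. Afterwards only O-H and O-acyl bonds change at these carbons.

Key step: step 12

Remark: benzoate locants are C1 (carboxyl), C2 (OH), C4 (OMe, the 5'-methoxy group of the trivial name) and C6 (chain). Open-chain precursors are numbered from the ester carbonyl, so chain C2 and C7 become ring C1 and C6.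

Step 1
Reactants: 1 (R)-2-propyloxirane; 2 8-bromooct-1-ene
Product: 4 (R)-tridec-12-en-4-ol, via oct-7-enylmagnesium bromide 3 (not isolated)
Conditions: 2, Mg, THF, rt to 45 °C; then CuI (10 mol %), 1, THF, −40 to 0 °C; aq NH4Cl
Reagents that add atoms: magnesium [Mg] (held only in 3)
Why: Ring opening of a terminal epoxide by a Grignard reagent under catalysis by monovalent copper is an SN2 attack at the unsubstituted CH2, so the C-O bond at the stereocentre is never broken and the (R) configuration of 1 passes into 4 (the descriptor stays R because the new chain outranks propyl).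

Step 2
Reactants: 4 (R)-tridec-12-en-4-ol
Product: 5 (R)-tridec-12-en-4-yl acetate
Conditions: Ac2O, Et3N, DMAP (5 mol %), CH2Cl2, 0 °C to rt
Reagents that add atoms: acetic anhydride CC(=O)OC(C)=O
Why: DMAP-catalysed O-acetylation forms only the O-acyl bond, so the configuration is retained, and the ester put on here is the acetate of the target and needs no later exchange.

Step 3
Reactants: 5 (R)-tridec-12-en-4-yl acetate
Product: 7 (R)-13-hydroxytridecan-4-yl acetate, via B-alkyl-9-BBN adduct 6 (not isolated)
Conditions: 9-BBN, THF, 0 °C to rt; then NaBO3·4H2O, H2O, rt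
Reagents that add atoms: sodium perborate [Na+].[Na+].O[B-]1(O)OO[B-](O)(O)OO1 (oxygen of the new hydroxyl); 9-BBN B1C2CCCC1CCC2 (boron cage, held only in 6)
Why: Brown hydroboration with 9-BBN is anti-Markovnikov on a terminal alkene and leaves esters alone, and the mild perborate oxidation exchanges boron for hydroxyl without hydrolysing the acetate.

Step 4
Reactants: 7 (R)-13-hydroxytridecan-4-yl acetate
Product: 8 (R)-10-acetoxytridecanoic acid
Conditions: TEMPO (20 mol %), PhI(OAc)2 (2.2 equiv), MeCN-H2O (1:1), rt
Reagents that add atoms: water O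
Why: The oxoammonium (TEMPO) oxidation in aqueous acetonitrile takes a primary alcohol through the aldehyde hydrate to the acid under weakly acidic conditions in which a secondary acetate is inert.

Step 5
Reactants: 8 (R)-10-acetoxytridecanoic acid
Product: 9 (R)-10-acetoxytridecanoyl chloride
Conditions: (COCl)2, DMF (cat.), CH2Cl2, 0 °C to rt; evaporation
Reagents that add atoms: oxalyl chloride ClC(=O)C(=O)Cl
Why: Vilsmeier-type activation with oxalyl chloride and catalytic DMF gives the acid chloride with only gaseous co-products, so 9 can be used after evaporation with the acetate untouched.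

Step 6
Reactants: 10 allyl hydrogen malonate
Product: 11 allyl 3-(1H-benzotriazol-1-yl)-3-oxopropanoate
Conditions: 1H-benzotriazole, DCC, CH2Cl2, 0 °C to rt
Reagents that add atoms: 1H-benzotriazole c1ccc2[nH]nnc2c1
Why: Carbodiimide coupling gives a storable N-acylbenzotriazole that is reactive enough to acylate an enolate on carbon yet far less prone to ketene formation than the corresponding malonyl chloride.

Step 7
Reactants: 11 allyl 3-(1H-benzotriazol-1-yl)-3-oxopropanoate; 12 2,2,6-trimethyl-4H-1,3-dioxin-4-one
Product: 14 allyl 4-(2,2-dimethyl-4-oxo-4H-1,3-dioxin-6-yl)-3-oxobutanoate, via lithium dienolate 13 (not isolated)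
Conditions: 12 (2.5 equiv), LiN(SiMe3)2 (2.5 equiv), THF, −78 °C; then 11, −78 to −20 °C; 1 M HCl
Reagents that add atoms: LiN(SiMe3)2 [Li+].C[Si](C)(C)[N-][Si](C)(C)C (lithium, held only in 13)
Why: In this crossed vinylogous Claisen condensation, kinetic deprotonation of 12 gives the extended dienolate, which active acyl donors acylate at the 6-methylene (gamma) carbon, and the surplus dienolate absorbs the acidic protons of donor and product.

Step 8
Reactants: 14 allyl 4-(2,2-dimethyl-4-oxo-4H-1,3-dioxin-6-yl)-3-oxobutanoate; 9 (R)-10-acetoxytridecanoyl chloride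
Product: 15 allyl (12R)-12-acetoxy-2-[2-(2,2-dimethyl-4-oxo-4H-1,3-dioxin-6-yl)acetyl]-3-oxopentadecanoate (C2 methine labile and largely enolised)
Conditions: MgCl2, pyridine, CH2Cl2, 0 °C; then 9, 0 °C to rt
Reagents that add atoms: none
Why: In this soft-enolisation C-acylation, magnesium chelation of the beta-keto ester lets pyridine deprotonate the methylene between ester and ketone, and the chelated enolate is acylated on carbon rather than oxygen; the new tricarbonyl methine carries no lasting stereochemistry and is lost in step 9.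

Step 9
Reactants: 15 allyl (12R)-12-acetoxy-2-[2-(2,2-dimethyl-4-oxo-4H-1,3-dioxin-6-yl)acetyl]-3-oxopentadecanoate
Product: 17 (R)-16-(2,2-dimethyl-4-oxo-4H-1,3-dioxin-6-yl)-13,15-dioxohexadecan-4-yl acetate, via tricarbonyl acid 16 (not isolated)
Conditions: Pd(PPh3)4 (5 mol %), morpholine, THF, 0 °C to rt
Reagents that add atoms: none
Why: In this Tsuji-Trost deallylation, zerovalent palladium ionises the allyl ester, morpholine takes up the allyl fragment and the freed tricarbonyl acid loses CO2 spontaneously, while the non-allylic secondary acetate and the dioxinone are not touched.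

Step 10
Reactants: 1 (R)-2-propyloxirane; 18 6-bromohex-1-ene
Product: 20 (R)-undec-10-en-4-ol, via hex-5-enylmagnesium bromide 19 (not isolated)
Conditions: 18, Mg, THF, rt to 45 °C; then CuI (10 mol %), 1, THF, −40 to 0 °C; aq NH4Cl
Reagents that add atoms: magnesium [Mg] (held only in 19)
Why: This is the same copper-catalysed SN2 epoxide opening at the CH2 terminus as in step 1, so the second (R) carbinol is taken from 1 without any bond to the stereocentre being broken.

Step 11
Reactants: 20 (R)-undec-10-en-4-ol; 21 1,3-bis(benzyloxy)-5-bromobenzene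
Product: 23 (R)-11-[3,5-bis(benzyloxy)phenyl]undecan-4-ol, via B-alkyl-9-BBN adduct 22 (not isolated)
Conditions: 9-BBN (2.2 equiv), THF, 0 °C to rt; then 21, PdCl2(dppf) (5 mol %), 3 M aq NaOH, THF, 65 °C
Reagents that add atoms: 9-BBN B1C2CCCC1CCC2 (boron cage, held only in 22)
Why: In this hydroboration and B-alkyl Suzuki-Miyaura coupling, 9-BBN adds to the terminal alkene faster than it reacts with the hindered carbinol, the surplus borane covers any O-borylation (reversed by the aqueous base), the dppf ligand holds back beta-hydride elimination, and the remote stereocentre is not involved, so no protecting group is needed.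

Step 12
Reactants: 17 (R)-16-(2,2-dimethyl-4-oxo-4H-1,3-dioxin-6-yl)-13,15-dioxohexadecan-4-yl acetate; 23 (R)-11-[3,5-bis(benzyloxy)phenyl]undecan-4-ol
Product: 27 (R)-11-[3,5-bis(benzyloxy)phenyl]undecan-4-yl 6-[(R)-9-acetoxydodecyl]-2,4-dihydroxybenzoate, via acylketene 24 (not isolated), via triketo ester 25 (not isolated), via aldol adduct 26 (not isolated)
Conditions: PhMe, 110 °C; cool, then Cs2CO3, THF, rt; then CF3CO2H, 0 °C to rt (one pot)
Reagents that add atoms: none
Why: At about 110 °C the dioxinone ring of 17 undergoes a retro hetero-Diels-Alder reaction, losing acetone to give the diketo-acylketene 24, whose unhindered sp carbon is attacked by the secondary hydroxyl of 23 (the only protic nucleophile in the flask) to form the ester C(=O)-O bond of triketo ester 25. Cs2CO3 then enolises the C2 methylene between the ester and the C3 ketone, and this carbon adds to the C7 ketone in an aldol that is 6-exo-trig at that carbonyl, closing the future C1-C6 bond and giving carbocycle 26; acid removes water and the two remaining ring ketones enolise, so the ring ends as the 2,4-dihydroxy-6-alkyl arene. The closest known reaction type is the thermolysis of diketo-dioxinones with alcohol capture and aldol aromatisation to resorcylate esters, which is established for hindered secondary alcohols; only the remote acetate is a new spectator. No lasting stereocentre is made (the two ring centres of 26 vanish on aromatisation), and because the acyl-oxygen bond is the one formed, the (R) carbinol of 23 keeps its configuration, as does the distant (R) acetate. The step needs C2-to-C7 carbon cyclisation to win over O-cyclisation to a 4-hydroxy-2-pyranone, and it needs the acetate and benzyl ethers to survive. A high concentration of 23 during the neutral thermolysis, the higher acidity and six-ring geometry of the C2 position, and a methanol-free carbonate followed by anhydrous acid secure these points.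

Step 13
Reactants: 27 (R)-11-[3,5-bis(benzyloxy)phenyl]undecan-4-yl 6-[(R)-9-acetoxydodecyl]-2,4-dihydroxybenzoate
Product: 28 (R)-11-[3,5-bis(benzyloxy)phenyl]undecan-4-yl 6-[(R)-9-acetoxydodecyl]-2-hydroxy-4-methoxybenzoate
Conditions: MeI (1.1 equiv), K2CO3 (1.2 equiv), acetone, rt
Reagents that add atoms: iodomethane CI
Why: In this Williamson O-methylation the C2 hydroxyl is tied up in a hydrogen bond to the ester carbonyl and shielded by it, so with one equivalent of MeI and a weak base only the free, more acidic C4 phenol reacts, a selectivity well known for 2,4-dihydroxybenzoates.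

Step 14
Reactants: 28 (R)-11-[3,5-bis(benzyloxy)phenyl]undecan-4-yl 6-[(R)-9-acetoxydodecyl]-2-hydroxy-4-methoxybenzoate
Product: 29 5'-methoxy-integracin A, (R)-11-(3,5-dihydroxyphenyl)undecan-4-yl 6-[(R)-9-acetoxydodecyl]-2-hydroxy-4-methoxybenzoate
Conditions: H2 (1 atm), Pd/C (10 wt %), EtOAc, rt
Reagents that add atoms: none
Why: Catalytic hydrogenolysis cleaves only the two benzylic C-O bonds, since neither ester oxygen sits on a benzylic carbon and the molecule holds no other reducible group.

Compound list
1 | (R)-2-propyloxirane | CCC[C@@H]1CO1 | starting material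
2 | 8-bromooct-1-ene | C=CCCCCCCBr | starting material
3 | oct-7-enylmagnesium bromide | C=CCCCCCC[Mg]Br | intermediate
4 | (R)-tridec-12-en-4-ol | CCC[C@@H](O)CCCCCCCC=C | intermediate
5 | (R)-tridec-12-en-4-yl acetate | CCC[C@@H](OC(C)=O)CCCCCCCC=C | intermediate
6 | (R)-13-(9-borabicyclo[3.3.1]nonan-9-yl)tridecan-4-yl acetate | CCC[C@@H](OC(C)=O)CCCCCCCCCB1C2CCCC1CCC2 | intermediate
7 | (R)-13-hydroxytridecan-4-yl acetate | CCC[C@@H](OC(C)=O)CCCCCCCCCO | intermediate
8 | (R)-10-acetoxytridecanoic acid | CCC[C@@H](OC(C)=O)CCCCCCCCC(=O)O | intermediate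
9 | (R)-10-acetoxytridecanoyl chloride | CCC[C@@H](OC(C)=O)CCCCCCCCC(=O)Cl | intermediate
10 | allyl hydrogen malonate | C=CCOC(=O)CC(=O)O | starting material
11 | allyl 3-(1H-benzotriazol-1-yl)-3-oxopropanoate | C=CCOC(=O)CC(=O)n1nnc2ccccc12 | intermediate
12 | 2,2,6-trimethyl-4H-1,3-dioxin-4-one | CC1=CC(=O)OC(C)(C)O1 | starting material
13 | lithium 2,2-dimethyl-6-methylidene-1,3-dioxin-4-olate (dienolate of 12) | [Li+].C=C1C=C([O-])OC(C)(C)O1 | intermediate
14 | allyl 4-(2,2-dimethyl-4-oxo-4H-1,3-dioxin-6-yl)-3-oxobutanoate | C=CCOC(=O)CC(=O)CC1=CC(=O)OC(C)(C)O1 | intermediate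
15 | allyl (12R)-12-acetoxy-2-[2-(2,2-dimethyl-4-oxo-4H-1,3-dioxin-6-yl)acetyl]-3-oxopentadecanoate (C2 labile) | CCC[C@@H](OC(C)=O)CCCCCCCCC(=O)C(C(=O)OCC=C)C(=O)CC1=CC(=O)OC(C)(C)O1 | intermediate
16 | (12R)-12-acetoxy-2-[2-(2,2-dimethyl-4-oxo-4H-1,3-dioxin-6-yl)acetyl]-3-oxopentadecanoic acid (C2 labile) | CCC[C@@H](OC(C)=O)CCCCCCCCC(=O)C(C(=O)O)C(=O)CC1=CC(=O)OC(C)(C)O1 | intermediate
17 | (R)-16-(2,2-dimethyl-4-oxo-4H-1,3-dioxin-6-yl)-13,15-dioxohexadecan-4-yl acetate | CCC[C@@H](OC(C)=O)CCCCCCCCC(=O)CC(=O)CC1=CC(=O)OC(C)(C)O1 | intermediate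
18 | 6-bromohex-1-ene | C=CCCCCBr | starting material
19 | hex-5-enylmagnesium bromide | C=CCCCC[Mg]Br | intermediate
20 | (R)-undec-10-en-4-ol | CCC[C@@H](O)CCCCCC=C | intermediate
21 | 1,3-bis(benzyloxy)-5-bromobenzene | Brc1cc(OCc2ccccc2)cc(OCc2ccccc2)c1 | starting material
22 | (R)-11-(9-borabicyclo[3.3.1]nonan-9-yl)undecan-4-ol | CCC[C@@H](O)CCCCCCCB1C2CCCC1CCC2 | intermediate
23 | (R)-11-[3,5-bis(benzyloxy)phenyl]undecan-4-ol | CCC[C@@H](O)CCCCCCCc1cc(OCc2ccccc2)cc(OCc2ccccc2)c1 | intermediate
24 | (R)-13,15,17,19-tetraoxononadec-18-en-4-yl acetate (diketo-acylketene) | CCC[C@@H](OC(C)=O)CCCCCCCCC(=O)CC(=O)CC(=O)C=C=O | intermediate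
25 | (R)-11-[3,5-bis(benzyloxy)phenyl]undecan-4-yl (R)-16-acetoxy-3,5,7-trioxononadecanoate | CCC[C@@H](OC(C)=O)CCCCCCCCC(=O)CC(=O)CC(=O)CC(=O)O[C@H](CCC)CCCCCCCc1cc(OCc2ccccc2)cc(OCc2ccccc2)c1 | intermediate
26 | (R)-11-[3,5-bis(benzyloxy)phenyl]undecan-4-yl 2-[(R)-9-acetoxydodecyl]-2-hydroxy-4,6-dioxocyclohexane-1-carboxylate (two transient ring centres undefined) | CCC[C@@H](OC(C)=O)CCCCCCCCC1(O)CC(=O)CC(=O)C1C(=O)O[C@H](CCC)CCCCCCCc2cc(OCc3ccccc3)cc(OCc3ccccc3)c2 | intermediate
27 | (R)-11-[3,5-bis(benzyloxy)phenyl]undecan-4-yl 6-[(R)-9-acetoxydodecyl]-2,4-dihydroxybenzoate | CCC[C@H](CCCCCCCCc1cc(O)cc(O)c1C(=O)O[C@H](CCC)CCCCCCCc1cc(OCc2ccccc2)cc(OCc2ccccc2)c1)OC(C)=O | intermediate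
28 | (R)-11-[3,5-bis(benzyloxy)phenyl]undecan-4-yl 6-[(R)-9-acetoxydodecyl]-2-hydroxy-4-methoxybenzoate | CCC[C@H](CCCCCCCCc1cc(OC)cc(O)c1C(=O)O[C@H](CCC)CCCCCCCc1cc(OCc2ccccc2)cc(OCc2ccccc2)c1)OC(C)=O | intermediate
29 | 5'-methoxy-integracin A | CCC[C@H](CCCCCCCCc1cc(OC)cc(O)c1C(=O)O[C@H](CCC)CCCCCCCc1cc(O)cc(O)c1)OC(C)=O | target

Total step count: 14. Longest linear sequence: 10 steps from 1 (steps 1, 2, 3, 4, 5, 8, 9, 12, 13, 14).

Steps most likely to fail

Step 12.
- The hindered carbinol may capture the ketene too slowly, so that intramolecular O-acylation or ketene dimerisation takes over. The acetate may also be lost or transferred during the basic phase.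
- The fallback sets out from 17 and comes back at 28; it separates ring construction from esterification.
- Et3N in CH2Cl2 should aromatise 17 with the dioxinone oxygens kept in place, giving the isopropylidene-protected resorcylate (R)-12-(7-hydroxy-2,2-dimethyl-4-oxo-4H-benzo[d][1,3]dioxin-5-yl)dodecan-4-yl acetate F1.
- MeI and K2CO3 in acetone then methylate its only free phenol to (R)-12-(7-methoxy-2,2-dimethyl-4-oxo-4H-benzo[d][1,3]dioxin-5-yl)dodecan-4-yl acetate F2.
- Irradiation of F2 at about 300 nm in CH2Cl2 in the presence of 23 expels acetone to give the ortho-quinoketene (R)-12-[3-methoxy-5-oxo-6-(oxomethylidene)cyclohexa-1,3-dien-1-yl]dodecan-4-yl acetate F3. The carbinol traps F3 under neutral conditions to give 28 directly, so step 13 is no longer needed.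

Step 7.
- Proton transfer from the acidic malonyl CH2 of the acyl donor to the dienolate, self-condensation of the dienolate and double acylation may erode the Claisen step.
- The fallback sets out from 12 (through its dienolate 13) and comes back at 14; it reverses the roles so that the dioxinone part becomes the acyl donor.
- The dienolate 13 is quenched with CO2 to give 2-(2,2-dimethyl-4-oxo-4H-1,3-dioxin-6-yl)acetic acid F4.
- Carbodiimide and DMAP coupling with Meldrum's acid gives 5-[2-(2,2-dimethyl-4-oxo-4H-1,3-dioxin-6-yl)-1-hydroxyethylidene]-2,2-dimethyl-1,3-dioxane-4,6-dione F5.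
- Alcoholysis of F5 with allyl alcohol in toluene at about 60 to 80 °C, below the temperature at which the dioxinone ring opens, releases acetone and CO2 and should give 14.

Step 11.
- Consumption of the borane by the free hydroxyl, protodeboronation, beta-hydride elimination or reduction of the aryl bromide may lower the coupling.
- The fallback sets out from 21 and 20 and comes back at 23; it forms a C=C bond by metathesis in place of the aryl-alkyl bond.
- Suzuki-Miyaura vinylation of 21 with potassium vinyltrifluoroborate (PdCl2(dppf), Et3N, n-PrOH, reflux) gives 1,3-bis(benzyloxy)-5-ethenylbenzene F6.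
- Cross metathesis of F6 with unprotected 20 (second-generation Grubbs catalyst, CH2Cl2, 40 °C) gives (R,E)-11-[3,5-bis(benzyloxy)phenyl]undec-10-en-4-ol F7, which has the same carbon count because one alkene carbon of each partner leaves as ethene.
- Diimide reduction (TsNHNH2, NaOAc, aqueous THF, reflux) saturates the alkene without touching the benzyl ethers and gives 23.

Further compounds
F1 | step 12 | (R)-12-(7-hydroxy-2,2-dimethyl-4-oxo-4H-benzo[d][1,3]dioxin-5-yl)dodecan-4-yl acetate | CCC[C@@H](OC(C)=O)CCCCCCCCc1cc(O)cc2OC(C)(C)OC(=O)c12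
F2 | step 12 | (R)-12-(7-methoxy-2,2-dimethyl-4-oxo-4H-benzo[d][1,3]dioxin-5-yl)dodecan-4-yl acetate | CCC[C@@H](OC(C)=O)CCCCCCCCc1cc(OC)cc2OC(C)(C)OC(=O)c12
F3 | step 12 | (R)-12-[3-methoxy-5-oxo-6-(oxomethylidene)cyclohexa-1,3-dien-1-yl]dodecan-4-yl acetate | CCC[C@@H](OC(C)=O)CCCCCCCCC1=CC(OC)=CC(=O)C1=C=O
F4 | step 7 | 2-(2,2-dimethyl-4-oxo-4H-1,3-dioxin-6-yl)acetic acid | CC1(C)OC(=O)C=C(CC(=O)O)O1
F5 | step 7 | 5-[2-(2,2-dimethyl-4-oxo-4H-1,3-dioxin-6-yl)-1-hydroxyethylidene]-2,2-dimethyl-1,3-dioxane-4,6-dione | CC1(C)OC(=O)C=C(CC(O)=C2C(=O)OC(C)(C)OC2=O)O1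
F6 | step 11 | 1,3-bis(benzyloxy)-5-ethenylbenzene | C=Cc1cc(OCc2ccccc2)cc(OCc2ccccc2)c1
F7 | step 11 | (R,E)-11-[3,5-bis(benzyloxy)phenyl]undec-10-en-4-ol | CCC[C@@H](O)CCCCC/C=C/c1cc(OCc2ccccc2)cc(OCc2ccccc2)c1
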